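All runs come from a simulation with made-up constants; the scatter is artificial.

The ratio of substrate charges between the gamma and eta runs is 2.24, yet the ratio of the percentages of substrate left at 25.0 h is 0.977, so these readings show a rate first order in c(substrate), and the flasks at 1.0 M can be read on the same percentage scale.

| flask | substrate | remark | time |
|---|---|---|---|
| eta | 0.67 M | run made earlier |  |
| gamma | 1.5 M | run made earlier |  |
| Friday's | 1.0 M |  | 40 h |
| Wednesday's | 1.0 M |  | 120 h |
| Sunday's | 1.0 M |  | 360 h |

| run | time / h | target / % | intermediate A / % | isomer of the product / % | intermediate B / % | substrate / % |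
|---|---|---|---|---|---|---|
| eta | 3.00 | 0 | 13.8 | 0 | 1.2 | 85.2 |
| eta | 8.00 | 0.1 | 28.3 | 0 | 5.7 | 64.2 |
| eta | 15.0 | 0 | 37.3 | 0.2 | 15.9 | 44.1 |
| eta | 25.0 | 1.6 | 37.2 | 0 | 30.1 | 26.0 |
| gamma | 3.00 | 0 | 14.6 | 0.2 | 1.2 | 85.1 |
| gamma | 8.00 | 0 | 29.0 | 0.4 | 6.8 | 64.5 |
| gamma | 15.0 | 0.8 | 37.1 | 0 | 16.7 | 44.6 |
| gamma | 25.0 | 1.9 | 37.0 | 0.6 | 31.2 | 25.4 |

(readings scatter by 0.5 percentage points)

1. which of these there is most of at the end, counted by the substrate in it, Friday's (isomer of the product / target / intermediate B / intermediate A / substrate)
2. which of these there is most of at the end, counted by the substrate in it, Wednesday's (isomer of the product / target / intermediate B / intermediate A / substrate)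
3. which of these there is most of at the end, counted by the substrate in it, Sunday's (isomer of the product / target / intermediate B / intermediate A / substrate)
4. final amount of the leader among these, as a percentage of the substrate charged, in Friday's
5. final amount of the leader among these, as a percentage of the substrate charged, in Wednesday's
6. final amount of the leader among these, as a percentage of the substrate charged, in Sunday's



At 25.0 h, the two runs taken together hold these amounts outside substrate, intermediate A and intermediate B:

gap in the balance = 9 percentage points

c(target) + c(isomer of the product) = 4.1 points

The recovered share, the part of what has left intermediate B that stands as target or isomer of the product, is then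

seen / (seen + gap) = 31.3%

Target makes up 85.4% of the recovered material. If Sunday's flask has drained its intermediate B, as a loss of 0.02 /h in the forecast's reading suggests, a gap that never returns puts target at a floor of 26.7%, while a gap wholly in transit puts it at a ceiling of 85.4%. The ceiling is loose, since the isomer readings behind it are 0% and 0.6% with a scatter of 0.5 points.

The forecast gives intermediate B at 43% for Friday's, target at 52% for Wednesday's and target at 90% for Sunday's, reasoning “At 360 h: nearly everything is target, less unknown isomer leakage, so about 90.” Its Sunday's value stands higher than the ceiling.

Friday's ends with intermediate B at 43.5%, Wednesday's with target at 32.3%, and Sunday's with target at 42.9%, higher than the floor and lower than the ceiling.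

    substrate → intermediate A (k = 1.52 × 10⁻⁵ /s)
    intermediate A → intermediate B (k = 1.37 × 10⁻⁵ /s)
    intermediate B → intermediate C (k = 3.25 × 10⁻⁶ /s)
    intermediate C → target (k = 4.71 × 10⁻⁵ /s)
    target ⇌ isomer of the product (K = 0.361, k = 2.36 × 10⁻⁵ /s)
    intermediate B → decomposed reagent (k = 2.26 × 10⁻⁶ /s)
    target → over-reaction product (k = 1.06 × 10⁻⁸ /s)

At 360 h in Sunday's, intermediate B passes into intermediate C 1.4 times as fast as into decomposed reagent, a selectivity factor that sends 59.0% towards intermediate C, and the recovered share of Sunday's, with decomposed reagent, intermediate C and over-reaction product as the gap, is 58.5%, higher than the 31.3% read from the eta and gamma runs at 25.0 h. In a neighbouring flask, Sunday's read at 4.0 d with intermediate B still at 31.7%, the recovered share is 55.2%.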